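## Structural features

The target is a 3,4-dihydroisocoumarin: benzene ring A is fused along C4a–C8a to a six-membered lactone ring B (C1 carbonyl, O2, C3, C4). Ring A carries a free phenol at C8, peri to the lactone carbonyl and hydrogen-bonded to it, and a methyl ether at C6. C3 bears an unbranched eleven-carbon chain (C1'–C11') that ends in a primary alcohol. C3 is the only stereocentre, (R)-configured, and no neighbouring stereocentre exists from which its configuration could be relayed. The fragile groups are the lactone (opened by hydroxide, alkoxides and organometallic reagents), the electron-rich resorcinol-type ring (easily over-halogenated or oxidised) and the two hydroxyl groups, which must be masked during organometallic steps. The real difficulty is the absolute configuration of an isolated carbinol whose two carbon neighbours are both methylene groups (benzylic C4 and C1'); they differ too little in size for a reliable asymmetric ketone reduction. A second difficulty is telling the C8 oxygen from the C6 oxygen. The key step uses the position of C3 between C4 and C1': C3 is delivered as a single carbon from dichloromethane, inserted between a C4–boron bond and a C1'–magnesium bond, and the boron left on C3 becomes O2. The symmetric 3,5-dioxygenated ring A makes both ortho carbons (future C8a) equivalent for the later introduction of C1.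

## Logic of the disconnections

**17 to 16.** The O–CH3 bond at C8 and the O–Si bond at C11' are cut. Both hydroxyls stay masked through all metal-mediated steps, and the C8 ether is the one that a Lewis acid can distinguish from the C6 ether because it can chelate together with the C1 carbonyl. The gain is that 17 arises from a fully protected lactone in one operation. The forward step must cleave only the peri ether and must not open ring B.

**16 to 15.** The C1–C8a and C1–O2 bonds are cut and C1 is removed as carbon monoxide. Ring B is the most sensitive part of the molecule, so it is formed only after every organometallic step. The gain is an open-chain aryl iodide carrying the C3 carbinol. The forward step needs oxidative addition at a C–I bond flanked by two ortho substituents and capture of the acyl group by the secondary hydroxyl, without breaking the C3–O bond.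

**15 to 14.** The C8a–I bond is cut. Because ring A of 14 is symmetric, both carbons ortho to the side chain are the same, and each is para to one methoxy group. The gain is a symmetric arene. The forward step must iodinate once, and not at the carbon between the two methoxy groups.

**14 to 13.** The C3–O bond is traced back to a C3–B bond. Oxidation of a boronic ester runs with retention, so the stereochemical problem moves to the boron-bearing carbon. The gain is that the auxiliary of 13 is released as 2 and can be recovered. The forward step must leave the silyl ether intact.

**13 to 6, 10 and 9 (through 11 and 12).** The C4–C3 and C3–C1' bonds are cut, so C3 becomes the carbon of 10. This removes the whole side-chain stereochemistry problem in one operation and splits the molecule into a benzylboron half, a one-carbon unit and the chain nucleophile 9. The forward step needs high diastereoselection in the first migration, which the diol of 6 must provide, and clean inversion in the second.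

**6 to 3 and 2 (through 4 and 5).** The C4–B bond and the two B–O bonds are cut. The benzylic chloride 3 is chosen over the bromide because its magnesium reagent 4 couples less with unreacted halide. The acid 5 is not stored but esterified at once with 2. The forward step must stop at one B–C bond.

**2 to 1.** The cyclohexyl rings are traced back to phenyl rings. 1 is an article of commerce in the (S,S) form, and hydrogenation does not touch the carbinol centres. The demand is arene saturation without benzylic C–O hydrogenolysis.

**9 to 8 to 7.** The C–Mg bond and the O–Si bond are cut. The silyl ether lets 7 be turned into a Grignard reagent, and the same group is removed in the last step by the acid formed there, so it costs no separate deprotection.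

## Other disconnections considered

**Alternative 1:** The cut is the O2–C3 bond of ring B.
- **Forward key step:** The allylic carbonate acid A2, 2,4-dimethoxy-6-[(2E)-4-(methoxycarbonyloxy)but-2-en-1-yl]benzoic acid, would be ionised by [Ir(cod)Cl]2 with a chiral phosphoramidite. The carboxylate oxygen would attack the internal allyl carbon, closing ring B and setting C3 in the vinyl lactone A1, (3S)-6,8-dimethoxy-3-vinyl-3,4-dihydroisocoumarin.
- **In its favour:** The chiral information is catalytic. Ring B and the C1 carbonyl exist before the stereocentre is made, so neither halogenation nor carbonylation is needed. The vinyl group allows chain extension by cross-metathesis with undec-10-en-1-ol A3 followed by hydrogenation.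
- **Against it here:**
  - A2 needs its own multistep assembly.
  - A1 is itself an allylic ester that the iridium catalyst could ionise again, with possible erosion of enantiomeric purity or drift to the linear isomer.
  - The cross-metathesis must engage a vinyl group on a branched, oxygen-bearing carbon.
  - Hydrogenation of the resulting allylic lactone could compete with hydrogenolysis of the C3–O2 bond.
- **Structure:** The alternative handles ring B and C3 together; the chosen plan sets C3 in an open chain and closes ring B later. The end game, selective cleavage of the C8 methyl ether, is the same, so the two are equal on that point.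
- **Mechanism:** Catalyst control at a pi-allyl intermediate stands against auxiliary control followed by a stereospecific migration. Catalytic use of chirality is the better feature of the alternative. The configurational stability of every intermediate after the stereo-defining event is the better feature of the chosen plan.
- **Step economy:** About equal. The steps saved on halogenation and carbonylation would be spent on A2 and on chain extension.

**Alternative 2:** The cut is the C4a–C8a bond, so ring A itself is built.
- **Forward key step:** The diketo-dioxinone A5, 6-[(6R)-6,17-bis(tert-butyldimethylsilyloxy)-2,4-dioxoheptadecyl]-2,2-dimethyl-4H-1,3-dioxin-4-one, would undergo an amine-mediated intramolecular aldol condensation of its dioxinone C5 onto the distal ketone. Dehydration and enolisation would give the benzodioxinone A4, 5-[(2R)-2,13-bis(tert-butyldimethylsilyloxy)tridecyl]-7-hydroxy-2,2-dimethyl-4H-1,3-benzodioxin-4-one.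
- **In its favour:** The two ring oxygens are born differentiated. The future C8 oxygen is held in the ketal and the future C6 oxygen is a free phenol ready for methylation. Desilylation of the C3 oxygen should then lead to lactonisation onto the dioxinone carbonyl, freeing the C8 phenol. On this point the alternative is better than the chosen plan, which depends on a selective ether cleavage. It also needs no transition metal, no halogenation and no carbon monoxide.
- **Against it here:**
  - A5 is a sensitive polycarbonyl compound that must be assembled by C-acylation with a chiral beta-silyloxy acyl donor, and that donor needs an asymmetric step and several steps of its own.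
  - The beta-silyloxy ketone in A5 could eliminate under the amine base before it aromatises.
  - The stereocentre has to be carried through these enolisable intermediates.
- **Structure:** The alternative spends its effort on ring A, which the chosen plan simply buys.
- **Mechanism:** A biomimetic aldol–aromatisation cascade stands against a stereospecific boron-to-carbon migration. Both are well understood, but the cascade has more competing pathways.
- **Step economy:** The alternative is longer and more linear.

**Alternative 3:** The cut removes three bonds at once: C4a–C4, C8a–C1 and C1–O2.
- **Forward key step:** A palladium/norbornene relay would start from 1-iodo-2,4-dimethoxybenzene A7 and the epoxide A8, (R)-2-[11-(tert-butyldimethylsilyloxy)undecyl]oxirane, under carbon monoxide. The epoxide CH2 would alkylate the free ortho position of A7, CO would insert at the ipso carbon after norbornene is expelled, and the alkoxide would close ring B to give the lactone A6, (3R)-3-[11-(tert-butyldimethylsilyloxy)undecyl]-6,8-dimethoxy-3,4-dihydroisocoumarin, which is identical with 16.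
- **In its favour:** Three bonds and ring B form in one step from two simple fragments. The stereocentre comes unchanged from an enantiopure epoxide. The sequence to 16 is shorter than in the chosen plan, so on step economy the alternative is better. The final step would be the same, so the end game is equal.
- **Against it here:**
  - The cascade has to alkylate a palladacycle with an unactivated, alkyl-substituted epoxide, which iodide can also open.
  - CO must be kept from inserting into the first arylpalladium species or from saturating the catalyst before the ortho alkylation.
  - Carbonylative termination is less secure than the simpler terminations of this relay.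
  - A8 would come from a kinetic resolution that discards half of the racemate.
- **Structure:** Both plans reach 16; the alternative makes ring B and the side-chain attachment together, the chosen plan one bond at a time.
- **Mechanism:** A multicomponent catalytic cascade with several competing channels stands against a sequence of individually reliable, stereospecific steps.
- **Step economy:** The alternative wins. On predictability of each step, the chosen plan wins.

Key step: step 5

## Route

Step 1
Reactants: 1 (1S,2S)-1,2-diphenylethane-1,2-diol [(S,S)-hydrobenzoin]
Product: 2 (1S,2S)-1,2-dicyclohexylethane-1,2-diol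
Conditions: H2 (5 bar), Rh/Al2O3 (5 wt %), MeOH, 50 °C
Reagents that add atoms: none
Why: Heterogeneous arene hydrogenation; rhodium saturates the phenyl rings with little benzylic C–O hydrogenolysis, and the two carbinol centres are not touched, so the (S,S) configuration is carried over.

Step 2
Reactants: 3 3,5-dimethoxybenzyl chloride; 2 (1S,2S)-1,2-dicyclohexylethane-1,2-diol
Product: 6 (4S,5S)-4,5-dicyclohexyl-2-(3,5-dimethoxybenzyl)-1,3,2-dioxaborolane, via 3,5-dimethoxybenzylmagnesium chloride 4 (not isolated), via (3,5-dimethoxybenzyl)boronic acid 5 (not isolated)
Conditions: Mg, I2 (cat.), Et2O, 0 °C (slow addition of 3); cannulated into B(OMe)3 (1.5 equiv), THF, −78 °C → rt; 1 M aq. HCl, 0 °C; ether phase + 2 (0.8 equiv), MgSO4, rt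
Reagents that add atoms: trimethyl borate, COB(OC)OC (the boron atom); magnesium, [Mg] (kept only in 4)
Why: Grignard formation, borylation with a trialkyl borate and esterification of the boronic acid with a diol; the benzylic chloride added slowly to magnesium in ether gives less Wurtz coupling than the bromide, inverse addition to excess borate limits the reaction to one B–C bond, and the air-sensitive acid 5 is condensed at once with 2 (the limiting component) to the chromatographically stable ester 6.

Step 3
Reactants: 7 11-bromoundecan-1-ol
Product: 8 [(11-bromoundecyl)oxy](tert-butyl)dimethylsilane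
Conditions: TBSCl (1.1 equiv), imidazole (1.5 equiv), CH2Cl2, 0 °C → rt
Reagents that add atoms: tert-butyldimethylsilyl chloride, CC(C)(C)[Si](C)(C)Cl
Why: Silylation of a primary alcohol with a silyl chloride and imidazole; the primary bromide is inert in CH2Cl2 at room temperature.

Step 4
Reactants: 8 [(11-bromoundecyl)oxy](tert-butyl)dimethylsilane
Product: 9 [11-(tert-butyldimethylsilyloxy)undecyl]magnesium bromide
Conditions: Mg turnings (1.5 equiv), I2 (cat.), THF, rt → 45 °C; titrated before use
Reagents that add atoms: magnesium, [Mg]
Why: Grignard formation by magnesium insertion into a primary C–Br bond; the silyl ether has no acidic hydrogen and does not react, and slow addition keeps Wurtz coupling low.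

Step 5
Reactants: 6 (4S,5S)-4,5-dicyclohexyl-2-(3,5-dimethoxybenzyl)-1,3,2-dioxaborolane; 10 dichloromethane; 9 [11-(tert-butyldimethylsilyloxy)undecyl]magnesium bromide
Product: 13 (4S,5S)-4,5-dicyclohexyl-2-[(2R)-13-(tert-butyldimethylsilyloxy)-1-(3,5-dimethoxyphenyl)tridecan-2-yl]-1,3,2-dioxaborolane, via (dichloromethyl)lithium 11 (not isolated), via (1R)-chloro boronic ester 12 (not isolated)
Conditions: 10 (1.6 equiv), n-BuLi (1.2 equiv), THF, −100 °C; 6 (1.0 equiv), −100 °C; ZnCl2 (1.0 equiv, dried, in THF), −100 °C → rt, 16 h; then 9 (2.5 equiv), −78 °C → rt, 16 h; aq. NH4Cl
Reagents that add atoms: none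
Why: The closest known reaction type is the Matteson homologation of a chiral diol boronic ester with LiCHCl2 and ZnCl2, followed by stereospecific Grignard substitution of the alpha-chloro boronic ester; no ring is closed. 11, formed from 10 and n-BuLi at −100 °C, adds to the trigonal boron of 6 faster than it deprotonates the benzylic C–H and gives a tetrahedral (dichloromethyl)borate. ZnCl2 bridges a dioxaborolane oxygen and the departing chloride, and the benzyl group shifts from boron to carbon antiperiplanar to that chloride, which forms C4–C3 and gives 12. The (S,S)-diol makes the two chlorides diastereotopic: in the favoured zinc chelate the chloride that stays points away from the zinc-bound chlorides and the nearer cyclohexyl group, which should give the (1R) centre. 9 then adds to the boron of 12 and its primary alkyl group migrates with inversion, expelling the second chloride and forming C3–C1'; the step is stereospecific, so the (2R) centre of 13 is controlled by the auxiliary alone. The step needs carbon rather than oxygen migration and no chloride-induced epimerisation of 12; ZnCl2, which binds free chloride, and the immediate use of 12 secure both. Single insertion is secured because 11 is consumed or destroyed before the mixture warms, and both migrating groups are unhindered primary carbons on a substrate that carries only ether groups. The excess of 9 covers the share that ZnCl2 takes up by transmetalation.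

Step 6
Reactants: 13 (4S,5S)-4,5-dicyclohexyl-2-[(2R)-13-(tert-butyldimethylsilyloxy)-1-(3,5-dimethoxyphenyl)tridecan-2-yl]-1,3,2-dioxaborolane
Product: 14 (2R)-13-(tert-butyldimethylsilyloxy)-1-(3,5-dimethoxyphenyl)tridecan-2-ol
Conditions: H2O2 (30 % aq.), NaOH (2 M aq.), THF, 0 °C → rt
Reagents that add atoms: hydrogen peroxide, OO
Why: Oxidation of the C–B bond by alkaline hydrogen peroxide: hydroperoxide adds to boron and C3 migrates from boron to oxygen with retention, so (2R)-13 gives (2R)-14; the silyl and aryl ethers are inert, and the diol 2 is set free for recovery.

Step 7
Reactants: 14 (2R)-13-(tert-butyldimethylsilyloxy)-1-(3,5-dimethoxyphenyl)tridecan-2-ol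
Product: 15 (2R)-13-(tert-butyldimethylsilyloxy)-1-(2-iodo-3,5-dimethoxyphenyl)tridecan-2-ol
Conditions: NIS (1.05 equiv), MeCN, 0 °C → rt, dark
Reagents that add atoms: N-iodosuccinimide, O=C1CCC(=O)N1I
Why: Electrophilic aromatic iodination; the two positions ortho to the side chain are equivalent by symmetry and each is para to one methoxy group and ortho to the other, whereas the carbon between the two methoxy groups is shielded on both sides; one equivalent of NIS at 0 °C should stop at mono-iodination and leave the secondary alcohol and the silyl ether alone.

Step 8
Reactants: 15 (2R)-13-(tert-butyldimethylsilyloxy)-1-(2-iodo-3,5-dimethoxyphenyl)tridecan-2-ol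
Product: 16 (3R)-3-[11-(tert-butyldimethylsilyloxy)undecyl]-6,8-dimethoxy-3,4-dihydro-1H-isochromen-1-one
Conditions: Pd(OAc)2 (5 mol %), Xantphos (7 mol %), Et3N (3 equiv), CO (1 atm), toluene, 80 °C
Reagents that add atoms: carbon monoxide, [C-]#[O+]
Why: Palladium-catalysed carbonylative lactonisation (intramolecular alkoxycarbonylation): zerovalent palladium inserts into the C–I bond, CO gives the aroylpalladium species and the tethered secondary hydroxyl attacks it to close the six-membered lactone while Et3N takes up HI; the C3–O bond is not broken, so the configuration is kept.

Step 9
Reactants: 16 (3R)-3-[11-(tert-butyldimethylsilyloxy)undecyl]-6,8-dimethoxy-3,4-dihydro-1H-isochromen-1-one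
Product: 17 (3R)-8-hydroxy-3-(11-hydroxyundecyl)-6-methoxy-3,4-dihydro-1H-isochromen-1-one
Conditions: BCl3 (1 M in CH2Cl2, 3 equiv), CH2Cl2, −78 → 0 °C; then MeOH, 0 °C → rt
Reagents that add atoms: none
Why: Chelation-controlled ether cleavage: BCl3 binds the lactone carbonyl and the peri methoxy oxygen at C8 in a six-membered chelate and chloride removes that methyl group only, the C6 ether lacking such assistance at low temperature; the methanol quench produces methanolic HCl, which should take off the primary silyl ether without opening the lactone.

## Compound list

1 | (1S,2S)-1,2-diphenylethane-1,2-diol | O[C@@H](c1ccccc1)[C@H](c1ccccc1)O | starting material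
2 | (1S,2S)-1,2-dicyclohexylethane-1,2-diol | O[C@@H](C1CCCCC1)[C@H](C1CCCCC1)O | intermediate
3 | 3,5-dimethoxybenzyl chloride | COc1cc(CCl)cc(OC)c1 | starting material
4 | 3,5-dimethoxybenzylmagnesium chloride | COc1cc(C[Mg]Cl)cc(OC)c1 | intermediate
5 | (3,5-dimethoxybenzyl)boronic acid | COc1cc(CB(O)O)cc(OC)c1 | intermediate
6 | (4S,5S)-4,5-dicyclohexyl-2-(3,5-dimethoxybenzyl)-1,3,2-dioxaborolane | COc1cc(CB2O[C@@H](C3CCCCC3)[C@H](C3CCCCC3)O2)cc(OC)c1 | intermediate
7 | 11-bromoundecan-1-ol | OCCCCCCCCCCCBr | starting material
8 | [(11-bromoundecyl)oxy](tert-butyl)dimethylsilane | CC(C)(C)[Si](C)(C)OCCCCCCCCCCCBr | intermediate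
9 | [11-(tert-butyldimethylsilyloxy)undecyl]magnesium bromide | Br[Mg]CCCCCCCCCCCO[Si](C)(C)C(C)(C)C | intermediate
10 | dichloromethane | ClCCl | starting material
11 | (dichloromethyl)lithium | [Li]C(Cl)Cl | intermediate
12 | (4S,5S)-2-[(1R)-1-chloro-2-(3,5-dimethoxyphenyl)ethyl]-4,5-dicyclohexyl-1,3,2-dioxaborolane | COc1cc(C[C@H](Cl)B2O[C@@H](C3CCCCC3)[C@H](C3CCCCC3)O2)cc(OC)c1 | intermediate
13 | (4S,5S)-4,5-dicyclohexyl-2-[(2R)-13-(tert-butyldimethylsilyloxy)-1-(3,5-dimethoxyphenyl)tridecan-2-yl]-1,3,2-dioxaborolane | COc1cc(C[C@@H](CCCCCCCCCCCO[Si](C)(C)C(C)(C)C)B2O[C@@H](C3CCCCC3)[C@H](C3CCCCC3)O2)cc(OC)c1 | intermediate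
14 | (2R)-13-(tert-butyldimethylsilyloxy)-1-(3,5-dimethoxyphenyl)tridecan-2-ol | COc1cc(C[C@@H](CCCCCCCCCCCO[Si](C)(C)C(C)(C)C)O)cc(OC)c1 | intermediate
15 | (2R)-13-(tert-butyldimethylsilyloxy)-1-(2-iodo-3,5-dimethoxyphenyl)tridecan-2-ol | COc1cc(OC)c(I)c(C[C@@H](CCCCCCCCCCCO[Si](C)(C)C(C)(C)C)O)c1 | intermediate
16 | (3R)-3-[11-(tert-butyldimethylsilyloxy)undecyl]-6,8-dimethoxy-3,4-dihydro-1H-isochromen-1-one | COc1cc(OC)c2c(c1)C[C@@H](CCCCCCCCCCCO[Si](C)(C)C(C)(C)C)OC2=O | intermediate
17 | (3R)-8-hydroxy-3-(11-hydroxyundecyl)-6-methoxy-3,4-dihydro-1H-isochromen-1-one | COc1cc(O)c2c(c1)C[C@@H](CCCCCCCCCCCO)OC2=O | target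

## Step count and risks

Total step count: 9 (8 if the diol 2 is purchased). Longest linear sequence: 7 steps (steps 1, 2, 5, 6, 7, 8, 9; the branch through steps 3 and 4 is equally long).

**Step 5 (key step).**
- Most likely to go wrong: loss of stereochemical purity through chloride-induced epimerisation of the alpha-chloro boronic ester before the Grignard reagent is added. Also possible are benzylic deprotonation next to boron by the carbenoid and base-induced loss of HCl from the beta-aryl chloro boronic ester, both of which would lower conversion.
- Fallback: the stereocentre is taken from a resolved epoxide and the C4a–C4 bond is made instead. It sets out from 9 and returns at 14.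
  - Iron-catalysed Kumada coupling of 9 with vinyl bromide (Fe(acac)3, THF/NMP, 0 °C) would give tert-butyldimethyl(tridec-12-en-1-yloxy)silane F1.
  - Epoxidation with mCPBA in CH2Cl2 would give racemic 2-[11-(tert-butyldimethylsilyloxy)undecyl]oxirane F2.
  - Hydrolytic kinetic resolution with (R,R)-(salen)Co(OAc), a complex of trivalent cobalt, and 0.55 equiv of water would consume the (S)-epoxide and leave (R)-2-[11-(tert-butyldimethylsilyloxy)undecyl]oxirane F3.
  - Opening of F3 at its CH2 group with purchased 3,5-dimethoxyphenylmagnesium chloride and CuI (cat.) in THF at −30 °C would give 14 with the C3–O bond untouched.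

**Step 8.**
- Most likely to go wrong: slow oxidative addition at the doubly ortho-substituted, electron-rich C–I bond, so that hydrodeiodination (through beta-hydride elimination from a palladium alkoxide of the secondary alcohol) or catalyst deactivation under CO overtakes lactonisation.
- Fallback: a polar carboxylation that sets out from 15 and returns at 16.
  - i-PrMgCl·LiCl (2.2 equiv, THF, −20 °C → rt) would deprotonate the hydroxyl and exchange the iodide.
  - Dry CO2 and an acidic work-up would give 2-[(2R)-13-(tert-butyldimethylsilyloxy)-2-hydroxytridecyl]-4,6-dimethoxybenzoic acid F4.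
  - F4 should close to 16 on warming with PPTS in toluene.

**Step 2.**
- Most likely to go wrong: Wurtz homocoupling during formation of the benzylic Grignard reagent, and protodeboronation or air oxidation of the free boronic acid before it is esterified.
- Fallback: the benzylic carbon is inserted into an aryl–boron bond. It sets out from 2 and returns at 6.
  - Condensation of 2 with purchased 3,5-dimethoxyphenylboronic acid (MgSO4, Et2O) would give (4S,5S)-4,5-dicyclohexyl-2-(3,5-dimethoxyphenyl)-1,3,2-dioxaborolane F5.
  - (Chloromethyl)lithium, generated in the presence of F5 from BrCH2Cl and n-BuLi in THF at −78 °C, would add to boron; aryl migration on warming would give 6.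

**Step 7.**
- Most likely to go wrong: iodination at the carbon between the two methoxy groups, or a second iodination at the other ortho position.
- Fallback: the ring closure itself fixes the position of attack and no aryl halide is needed. It sets out from 14 and returns at 16, passing by step 8 as well.
  - MOMCl and i-Pr2NEt in CH2Cl2 would give the methoxymethyl ether (2R)-13-(tert-butyldimethylsilyloxy)-1-(3,5-dimethoxyphenyl)-2-(methoxymethoxy)tridecane F6.
  - TMSOTf (cat.) in CH2Cl2 at −40 °C would ionise the acetal, and oxa-Pictet–Spengler closure onto either equivalent ortho carbon would give (3R)-3-[11-(tert-butyldimethylsilyloxy)undecyl]-6,8-dimethoxy-3,4-dihydro-1H-isochromene F7.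
  - Oxidation of the doubly activated C1 methylene with KMnO4/CuSO4·5H2O in CH2Cl2 would give 16.

**Step 9.**
- Most likely to go wrong: loss of discrimination between the two aryl methyl ethers, or incomplete removal of the silyl group in the quench.
- Fallback: cleave everything and re-methylate selectively. It sets out from 16 and returns at 17.
  - BBr3 in CH2Cl2 (−78 → 0 °C) would remove both methyl groups and the silyl group to give (3R)-6,8-dihydroxy-3-(11-hydroxyundecyl)-3,4-dihydro-1H-isochromen-1-one F8.
  - MeI (1.05 equiv) with K2CO3 in acetone should methylate only the C6 phenol, since the C8 phenol is held in a hydrogen bond to the lactone carbonyl and the primary alcohol is not acidic enough; this gives 17.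

Further compounds

F1 | step 5 | tert-butyldimethyl(tridec-12-en-1-yloxy)silane | C=CCCCCCCCCCCCO[Si](C)(C)C(C)(C)C
F2 | step 5 | racemic 2-[11-(tert-butyldimethylsilyloxy)undecyl]oxirane | CC(C)(C)[Si](C)(C)OCCCCCCCCCCCC1CO1
F3 | step 5 | (R)-2-[11-(tert-butyldimethylsilyloxy)undecyl]oxirane | CC(C)(C)[Si](C)(C)OCCCCCCCCCCC[C@@H]1CO1
F4 | step 8 | 2-[(2R)-13-(tert-butyldimethylsilyloxy)-2-hydroxytridecyl]-4,6-dimethoxybenzoic acid | COc1cc(OC)c(C(=O)O)c(C[C@@H](CCCCCCCCCCCO[Si](C)(C)C(C)(C)C)O)c1
F5 | step 2 | (4S,5S)-4,5-dicyclohexyl-2-(3,5-dimethoxyphenyl)-1,3,2-dioxaborolane | COc1cc(B2O[C@@H](C3CCCCC3)[C@H](C3CCCCC3)O2)cc(OC)c1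
F6 | step 7 | (2R)-13-(tert-butyldimethylsilyloxy)-1-(3,5-dimethoxyphenyl)-2-(methoxymethoxy)tridecane | COc1cc(C[C@@H](CCCCCCCCCCCO[Si](C)(C)C(C)(C)C)OCOC)cc(OC)c1
F7 | step 7 | (3R)-3-[11-(tert-butyldimethylsilyloxy)undecyl]-6,8-dimethoxy-3,4-dihydro-1H-isochromene | COc1cc(OC)c2c(c1)C[C@@H](CCCCCCCCCCCO[Si](C)(C)C(C)(C)C)OC2
F8 | step 9 | (3R)-6,8-dihydroxy-3-(11-hydroxyundecyl)-3,4-dihydro-1H-isochromen-1-one | Oc1cc(O)c2c(c1)C[C@@H](CCCCCCCCCCCO)OC2=O
A1 | alternative 1 | (3S)-6,8-dimethoxy-3-vinyl-3,4-dihydroisocoumarin | COc1cc(OC)c2c(c1)C[C@@H](C=C)OC2=O
A2 | alternative 1 | 2,4-dimethoxy-6-[(2E)-4-(methoxycarbonyloxy)but-2-en-1-yl]benzoic acid | COC(=O)OC/C=C/Cc1cc(OC)cc(OC)c1C(=O)O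
A3 | alternative 1 | undec-10-en-1-ol | C=CCCCCCCCCCO
A4 | alternative 2 | 5-[(2R)-2,13-bis(tert-butyldimethylsilyloxy)tridecyl]-7-hydroxy-2,2-dimethyl-4H-1,3-benzodioxin-4-one | CC1(C)OC(=O)c2c(O1)cc(O)cc2C[C@@H](CCCCCCCCCCCO[Si](C)(C)C(C)(C)C)O[Si](C)(C)C(C)(C)C
A5 | alternative 2 | 6-[(6R)-6,17-bis(tert-butyldimethylsilyloxy)-2,4-dioxoheptadecyl]-2,2-dimethyl-4H-1,3-dioxin-4-one | CC1(C)OC(=O)C=C(O1)CC(=O)CC(=O)C[C@@H](CCCCCCCCCCCO[Si](C)(C)C(C)(C)C)O[Si](C)(C)C(C)(C)C
A6 | alternative 3 | (3R)-3-[11-(tert-butyldimethylsilyloxy)undecyl]-6,8-dimethoxy-3,4-dihydroisocoumarin | COc1cc(OC)c2c(c1)C[C@@H](CCCCCCCCCCCO[Si](C)(C)C(C)(C)C)OC2=O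
A7 | alternative 3 | 1-iodo-2,4-dimethoxybenzene | COc1ccc(I)c(OC)c1
A8 | alternative 3 | (R)-2-[11-(tert-butyldimethylsilyloxy)undecyl]oxirane | CC(C)(C)[Si](C)(C)OCCCCCCCCCCC[C@@H]1CO1
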